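## Retrosynthetic overview

1. The carbinol–alkene bond of the butenol chain is cut last: ring-A (1R)-aldehyde plus ring-B (E)-alkenyl iodide, joined by Nozaki–Hiyama–Kishi coupling.
2. The strategy rests on ring A: a cyclohexene whose C4=C5 alkene lies between the gem-dimethyl carbon C6 and C3H2, with C3 leading to the methylidene carbon C2 and the methine C1 between C6 and C2. This is the adduct pattern of a 1,1-dimethyl diene and the conjugated C=C of an allene, so C1–C6 and C2–C3 are cut by a [4+2] of 4-methylpenta-1,3-diene with an N-allenoyl oxazolidinone whose auxiliary sets C1.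
3. Ring B is not built but bought as (S)-cyclohex-3-ene-1-carboxylic acid. Its alkene becomes the cis-bromohydrin (iodolactone, cis-epoxide, sulfonate, bromide by inversion, methyl addition) and its carboxyl becomes the (E)-iodopropenyl group.
4. Ring order: ring A is the only ring closed (step 3); ring B comes from the chiral pool; the two are joined in the last step.

Key step: step 3

Assumption: 4-methylpenta-1,3-diene is used free of its 2-methyl isomer, and the carbinol centre formed in step 14 is assigned with the Felkin–Anh model, the quaternary C6 acting as the large substituent.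

## Route

Step 1
Reactants: 1 (S)-4-benzyloxazolidin-2-one; 2 but-3-ynoic acid
Product: 5 (S)-4-benzyl-3-(but-3-ynoyl)oxazolidin-2-one, via mixed pivalic anhydride 3 (not isolated), via lithiated oxazolidinone 4 (not isolated)
Conditions: 2, PivCl, Et3N, THF, −20 °C; 1, n-BuLi, THF, −78 °C; combine, −78 → 0 °C; aq. NH4Cl
Reagents that add atoms: pivaloyl chloride, CC(C)(C)C(=O)Cl (pivaloyl group of 3 only); n-butyllithium, [Li]CCCC (lithium of 4 only)
Why: N-Acylation of the lithium oxazolidinide by a mixed pivalic anhydride (standard Evans imide formation); the nucleophile attacks the unhindered but-3-ynoyl carbonyl, and any early propargyl-to-allenyl shift of the acyl group is harmless because step 2 completes it.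

Step 2
Reactants: 5 (S)-4-benzyl-3-(but-3-ynoyl)oxazolidin-2-one
Product: 6 (S)-4-benzyl-3-(buta-2,3-dienoyl)oxazolidin-2-one
Conditions: Et3N (0.2 equiv), CH2Cl2, 0 °C, stopped at full conversion
Reagents that add atoms: none
Why: Base-catalysed propargyl–allenyl prototropic isomerisation: the CH2 between the imide carbonyl and the alkyne is acidic enough for catalytic Et3N, reprotonation at the terminal carbon gives the conjugated allene, and the mild base and short time keep it from moving on to the but-2-ynoyl isomer.

Step 3
Reactants: 6 (S)-4-benzyl-3-(buta-2,3-dienoyl)oxazolidin-2-one; 7 4-methylpenta-1,3-diene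
Product: 8 (S)-4-benzyl-3-[(1R)-6,6-dimethyl-2-methylidenecyclohex-4-ene-1-carbonyl]oxazolidin-2-one
Conditions: 7 (5 equiv), Me2AlCl (1.5 equiv), CH2Cl2, −78 → −30 °C; cold 1 M HCl
Reagents that add atoms: none
Why: Me2AlCl chelates both imide carbonyls, which locks the s-cis allenoyl conformer and activates the conjugated C=C, and the diene adds in a concerted but strongly asynchronous [4+2] transition state in which its unsubstituted CH2 terminus bonds first to the central allene carbon and the CMe2 terminus then closes on the carbonyl-bearing carbon, leaving the distal allene C=C as the exocyclic methylene. The closest known reaction types are the Lewis-acid-promoted Diels–Alder reaction of chelated N-enoyl oxazolidinones (Evans) and Lewis-acid-promoted Diels–Alder reactions of allenic esters. Ring A closes as a six-membered ring by suprafacial [4+2] cycloaddition, forming the C1–C6 and C2–C3 bonds. The single new stereocentre C1 is controlled by the auxiliary: in the chelate the benzyl group covers the Cα-Re face, the diene adds to the Cα-Si face, and the (S)-auxiliary should therefore give (1R). The step needs regioselectivity (donor CMe2 terminus to the α-carbon, nucleophilic CH2 terminus to the electrophilic central carbon), periselectivity for the conjugated C=C and for six- over four-membered closure (low temperature, excess diene, a proton-scavenging methylaluminium Lewis acid, and the doubly activated dienophile that compensates for the cis-methyl of the diene), and facial selectivity (benzyl group).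

Step 4
Reactants: 8 (S)-4-benzyl-3-[(1R)-6,6-dimethyl-2-methylidenecyclohex-4-ene-1-carbonyl]oxazolidin-2-one
Product: 9 [(1R)-6,6-dimethyl-2-methylidenecyclohex-4-en-1-yl]methanol
Conditions: LiBH4, THF, 0 °C → rt; aq. NaOH work-up; 1 recovered
Reagents that add atoms: none
Why: Reductive cleavage of the N-acyl oxazolidinone with LiBH4 (lithium-chelated hydride delivery to the exocyclic carbonyl) releases the primary alcohol and the auxiliary under non-basic conditions, so the allylic C1 stereocentre and the skipped diene are untouched.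

Step 5
Reactants: 9 [(1R)-6,6-dimethyl-2-methylidenecyclohex-4-en-1-yl]methanol
Product: 10 (1R)-6,6-dimethyl-2-methylidenecyclohex-4-ene-1-carbaldehyde
Conditions: Dess–Martin periodinane, pyridine, CH2Cl2, 0 °C; used directly
Reagents that add atoms: none
Why: Dess–Martin oxidation under buffered, neutral conditions gives the β,γ-unsaturated aldehyde without epimerising C1 or drawing the exocyclic alkene into conjugation.

Step 6
Reactants: 11 (S)-cyclohex-3-ene-1-carboxylic acid
Product: 12 (1S,4S,5S)-4-iodo-6-oxabicyclo[3.2.1]octan-7-one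
Conditions: I2, KI, NaHCO3, H2O/CH2Cl2, rt, dark
Reagents that add atoms: iodine, II
Why: Iodolactonisation: the carboxylate opens the iodonium ion intramolecularly in anti fashion, which fixes the lactone oxygen at C3 cis to C1 and iodine at C4 trans, so the existing C1 stereocentre sets both new centres.

Step 7
Reactants: 12 (1S,4S,5S)-4-iodo-6-oxabicyclo[3.2.1]octan-7-one
Product: 13 ethyl (1S,3S,6R)-7-oxabicyclo[4.1.0]heptane-3-carboxylate
Conditions: K2CO3, EtOH, rt
Reagents that add atoms: ethanol, CCO
Why: Ethanolysis of the lactone frees the C3 alkoxide, which is trans-diaxial to the C4–I bond and closes by intramolecular SN2 (Williamson-type epoxide formation, inversion at C4) to the epoxide cis to the ester.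

Step 8
Reactants: 13 ethyl (1S,3S,6R)-7-oxabicyclo[4.1.0]heptane-3-carboxylate
Product: 14 ethyl (1S,3R,4R)-4-hydroxy-3-[(methylsulfonyl)oxy]cyclohexane-1-carboxylate
Conditions: MsOH (1.05 equiv), CH2Cl2, −20 → 0 °C
Reagents that add atoms: methanesulfonic acid, CS(=O)(=O)O
Why: Acid-mediated epoxide opening by methanesulfonate in the trans-diaxial (Fürst–Plattner) mode: attack at C3, the carbon 1,3 to the ester, with inversion gives the C3 sulfonate trans and the C4 hydroxyl cis to the ester, the regiochemistry known for nucleophilic openings of this epoxide.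

Step 9
Reactants: 14 ethyl (1S,3R,4R)-4-hydroxy-3-[(methylsulfonyl)oxy]cyclohexane-1-carboxylate
Product: 15 ethyl (1S,3R)-3-[(methylsulfonyl)oxy]-4-oxocyclohexane-1-carboxylate
Conditions: Dess–Martin periodinane, CH2Cl2, rt
Reagents that add atoms: none
Why: Dess–Martin oxidation of the secondary alcohol to the ketone under neutral conditions that neither displace the sulfonate nor epimerise C3.

Step 10
Reactants: 15 ethyl (1S,3R)-3-[(methylsulfonyl)oxy]-4-oxocyclohexane-1-carboxylate
Product: 16 ethyl (1S,3S)-3-bromo-4-oxocyclohexane-1-carboxylate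
Conditions: LiBr (1.05 equiv), acetone, 0 °C; neutral work-up, used directly
Reagents that add atoms: lithium bromide, [Li+].[Br-]
Why: SN2 displacement at the carbonyl-activated α-carbon (Finkelstein-type), fastest for the axial sulfonate, proceeds with inversion at C3 and gives the equatorial bromide cis to the ester, which is also the isomer expected to be preferred at equilibrium in a polar medium, so bromide exchange does not work against it.

Step 11
Reactants: 16 ethyl (1S,3S)-3-bromo-4-oxocyclohexane-1-carboxylate
Product: 17 ethyl (1S,3S,4R)-3-bromo-4-hydroxy-4-methylcyclohexane-1-carboxylate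
Conditions: MeMgBr (1.2 equiv), THF/Et2O, −78 °C; aq. NH4Cl at −78 °C
Reagents that add atoms: methylmagnesium bromide, C[Mg]Br
Why: Grignard addition to the ketone at −78 °C (ester untouched): methyl adds anti to the C–Br bond (Cornforth/polar Felkin–Anh attack on the axial-bromide conformer, and equatorial attack on the diequatorial conformer leads to the same product), so the new C4 carbinol should carry OH cis to bromine and to the ester and an equatorial methyl; the cis halohydrin cannot close to an epoxide.

Step 12
Reactants: 17 ethyl (1S,3S,4R)-3-bromo-4-hydroxy-4-methylcyclohexane-1-carboxylate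
Product: 19 (1R,2S,4S)-2-bromo-4-ethynyl-1-methylcyclohexan-1-ol, via bromohydrin aldehyde 18 (not isolated)
Conditions: DIBAL-H (2.2 equiv), CH2Cl2, −78 °C; MeOH; then K2CO3, dimethyl (1-diazo-2-oxopropyl)phosphonate, MeOH, 0 °C → rt
Reagents that add atoms: dimethyl (1-diazo-2-oxopropyl)phosphonate, CC(=O)C(=[N+]=[N-])P(=O)(OC)OC
Why: DIBAL-H half-reduction of the ester (the tetrahedral aluminate is stable at −78 °C) followed in the same flask by Seyferth–Gilbert homologation with the Ohira–Bestmann reagent; the formyl-bearing carbon is equatorial and thus already the thermodynamically preferred epimer, so the mild base cannot degrade it.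

Step 13
Reactants: 19 (1R,2S,4S)-2-bromo-4-ethynyl-1-methylcyclohexan-1-ol
Product: 21 (1R,2S,4S)-2-bromo-4-[(1E)-1-iodoprop-1-en-2-yl]-1-methylcyclohexan-1-ol, via alkenylalane 20 (not isolated)
Conditions: AlMe3 (4 equiv), Cp2ZrCl2 (0.3 equiv), CH2Cl2, 0 °C → rt; then I2, THF, −30 → 0 °C; aq. Na2S2O3/NaHCO3
Reagents that add atoms: trimethylaluminium, C[Al](C)C; iodine, II
Why: Negishi zirconium-catalysed carboalumination adds methyl and aluminium syn across the terminal alkyne with aluminium on the terminal carbon, and iodinolysis of the C–Al bond with retention gives the (E)-2-methyl-1-iodoalkene; the tertiary alcohol is carried as its aluminium alkoxide and the secondary bromide is inert.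

Step 14
Reactants: 10 (1R)-6,6-dimethyl-2-methylidenecyclohex-4-ene-1-carbaldehyde; 21 (1R,2S,4S)-2-bromo-4-[(1E)-1-iodoprop-1-en-2-yl]-1-methylcyclohexan-1-ol
Product: 23 (1R,2E)-3-[(1S,3S,4R)-3-bromo-4-hydroxy-4-methylcyclohexyl]-1-[(1R)-6,6-dimethyl-2-methylidenecyclohex-4-en-1-yl]but-2-en-1-ol, via alkenylchromium species 22 (not isolated)
Conditions: CrCl2 (5 equiv), NiCl2 (1 mol%), DMSO, rt; aq. NH4Cl
Reagents that add atoms: chromium(II) chloride, Cl[Cr]Cl (chromium and chloride of 22 only)
Why: Nozaki–Hiyama–Kishi coupling: nickel-catalysed formation of the alkenylchromium(III) species with retention of alkene geometry and its chemoselective addition to the aldehyde in the presence of the free alcohol and the secondary bromide; the new carbinol centre is set by Felkin–Anh control from C1 of ring A (quaternary C6 anti to the incoming alkenyl group), which is expected to favour the (1R) alcohol, the minor epimer being removed by chromatography.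

## Compound list

1 | (S)-4-benzyloxazolidin-2-one | O=C1N[C@@H](Cc2ccccc2)CO1 | starting material
2 | but-3-ynoic acid | C#CCC(=O)O | starting material
3 | but-3-ynoic pivalic anhydride | C#CCC(=O)OC(=O)C(C)(C)C | intermediate
4 | lithium (S)-4-benzyl-2-oxooxazolidin-3-ide | [Li]N1[C@@H](Cc2ccccc2)COC1=O | intermediate
5 | (S)-4-benzyl-3-(but-3-ynoyl)oxazolidin-2-one | C#CCC(=O)N1[C@@H](Cc2ccccc2)COC1=O | intermediate
6 | (S)-4-benzyl-3-(buta-2,3-dienoyl)oxazolidin-2-one | C=C=CC(=O)N1[C@@H](Cc2ccccc2)COC1=O | intermediate
7 | 4-methylpenta-1,3-diene | CC(C)=CC=C | starting material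
8 | (S)-4-benzyl-3-[(1R)-6,6-dimethyl-2-methylidenecyclohex-4-ene-1-carbonyl]oxazolidin-2-one | C=C1CC=CC(C)(C)[C@@H]1C(=O)N1[C@@H](Cc2ccccc2)COC1=O | intermediate
9 | [(1R)-6,6-dimethyl-2-methylidenecyclohex-4-en-1-yl]methanol | C=C1CC=CC(C)(C)[C@@H]1CO | intermediate
10 | (1R)-6,6-dimethyl-2-methylidenecyclohex-4-ene-1-carbaldehyde | C=C1CC=CC(C)(C)[C@@H]1C=O | intermediate
11 | (S)-cyclohex-3-ene-1-carboxylic acid | O=C(O)[C@@H]1CC=CCC1 | starting material
12 | (1S,4S,5S)-4-iodo-6-oxabicyclo[3.2.1]octan-7-one | O=C1[C@@H]2C[C@H](O1)[C@@H](I)CC2 | intermediate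
13 | ethyl (1S,3S,6R)-7-oxabicyclo[4.1.0]heptane-3-carboxylate | CCOC(=O)[C@@H]1C[C@@H]2O[C@@H]2CC1 | intermediate
14 | ethyl (1S,3R,4R)-4-hydroxy-3-[(methylsulfonyl)oxy]cyclohexane-1-carboxylate | CCOC(=O)[C@@H]1C[C@@H](OS(C)(=O)=O)[C@H](O)CC1 | intermediate
15 | ethyl (1S,3R)-3-[(methylsulfonyl)oxy]-4-oxocyclohexane-1-carboxylate | CCOC(=O)[C@@H]1C[C@@H](OS(C)(=O)=O)C(=O)CC1 | intermediate
16 | ethyl (1S,3S)-3-bromo-4-oxocyclohexane-1-carboxylate | CCOC(=O)[C@@H]1C[C@H](Br)C(=O)CC1 | intermediate
17 | ethyl (1S,3S,4R)-3-bromo-4-hydroxy-4-methylcyclohexane-1-carboxylate | CCOC(=O)[C@@H]1C[C@H](Br)[C@](C)(O)CC1 | intermediate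
18 | (1S,3S,4R)-3-bromo-4-hydroxy-4-methylcyclohexane-1-carbaldehyde | O=C[C@@H]1C[C@H](Br)[C@](C)(O)CC1 | intermediate
19 | (1R,2S,4S)-2-bromo-4-ethynyl-1-methylcyclohexan-1-ol | C#C[C@@H]1C[C@H](Br)[C@](C)(O)CC1 | intermediate
20 | (E)-alkenyldimethylalane of 19 as its O-dimethylaluminium alkoxide | C[Al](C)/C=C(\C)[C@@H]1C[C@H](Br)[C@](C)(O[Al](C)C)CC1 | intermediate
21 | (1R,2S,4S)-2-bromo-4-[(1E)-1-iodoprop-1-en-2-yl]-1-methylcyclohexan-1-ol | I/C=C(\C)[C@@H]1C[C@H](Br)[C@](C)(O)CC1 | intermediate
22 | (E)-alkenylchromium(III) dichloride from 21 | Cl[Cr](Cl)/C=C(\C)[C@@H]1C[C@H](Br)[C@](C)(O)CC1 | intermediate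
23 | (1R,2E)-3-[(1S,3S,4R)-3-bromo-4-hydroxy-4-methylcyclohexyl]-1-[(1R)-6,6-dimethyl-2-methylidenecyclohex-4-en-1-yl]but-2-en-1-ol | C=C1CC=CC(C)(C)[C@@H]1[C@H](O)/C=C(\C)[C@H]1CC[C@@](C)(O)[C@@H](Br)C1 | target

## Totals and risks

Total step count: 14. Longest linear sequence: 9 steps (11 to 23, steps 6–14).

Steps most likely to fail:

1. Step 3. The cis-methyl of the diene disfavours its s-cis form, so cationic oligomerisation of the diene, or closure of a zwitterionic intermediate to a four-membered ring, may outpace six-membered ring closure. The fallback changes the cycloaddition partner to a 2-silyloxy diene and removes the oxygen afterwards. It sets out from 6, which is treated with the silyl dienol ether of mesityl oxide, 4-methyl-2-[(trimethylsilyl)oxy]penta-1,3-diene F1 (from mesityl oxide, LDA, TMSCl, THF, −78 °C), and Me2AlCl at −78 °C. The far more nucleophilic CH2 terminus should add in a Mukaiyama–Michael sense to the central allene carbon, and the aluminium enolate should then close on the silyloxyallyl cation at the CMe2 terminus under the same auxiliary control. This stepwise polar [4+2] would give (S)-4-benzyl-3-{(1R)-6,6-dimethyl-2-methylidene-4-[(trimethylsilyl)oxy]cyclohex-4-ene-1-carbonyl}oxazolidin-2-one F2. Exchange of silicon for triflyl with retention of the enol regiochemistry (CsF, PhNTf2, DME) would give the enol triflate (S)-4-benzyl-3-{(1R)-6,6-dimethyl-2-methylidene-4-[(trifluoromethylsulfonyl)oxy]cyclohex-4-ene-1-carbonyl}oxazolidin-2-one F3. Palladium-catalysed reduction (Pd(PPh3)4, Bu3SnH, LiCl, THF) then returns the route to 8.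

2. Step 14. Facial discrimination at the hindered aldehyde may be poor or inverted, giving much of the carbinol epimer. The fallback moves stereocontrol from substrate to reagent. It sets out from the product mixture of 23 and (1S,2E)-3-[(1S,3S,4R)-3-bromo-4-hydroxy-4-methylcyclohexyl]-1-[(1R)-6,6-dimethyl-2-methylidenecyclohex-4-en-1-yl]but-2-en-1-ol F5. The mixture is oxidised (Dess–Martin periodinane, pyridine, CH2Cl2) to (2E)-3-[(1S,3S,4R)-3-bromo-4-hydroxy-4-methylcyclohexyl]-1-[(1R)-6,6-dimethyl-2-methylidenecyclohex-4-en-1-yl]but-2-en-1-one F6. This enone is reduced with 2-methyl-CBS-oxazaborolidine (whichever enantiomer gives the 1R carbinol) and catecholborane (toluene, −78 °C), the bulky ring-A residue taking the role of the large ketone substituent, which should return the route to 23.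

3. Step 4. The acyl carbonyl is flanked by C6 and C2, so hydride attack at the ring carbonyl of the auxiliary (endocyclic cleavage) may compete. The fallback replaces direct reduction by hydrolysis and separate reduction. It sets out from 8: LiOH/H2O2 (THF–H2O, 0 °C), in which hydroperoxide attacks the exocyclic carbonyl selectively, would give (1R)-6,6-dimethyl-2-methylidenecyclohex-4-ene-1-carboxylic acid F4 with recovery of 1. LiAlH4 (Et2O, 0 °C) then reduces F4 and returns the route to 9.

Further compounds
F1 | step 3 | 4-methyl-2-[(trimethylsilyl)oxy]penta-1,3-diene | CC(C)=CC(=C)O[Si](C)(C)C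
F2 | step 3 | (S)-4-benzyl-3-{(1R)-6,6-dimethyl-2-methylidene-4-[(trimethylsilyl)oxy]cyclohex-4-ene-1-carbonyl}oxazolidin-2-one | C=C1CC(O[Si](C)(C)C)=CC(C)(C)[C@@H]1C(=O)N1[C@@H](Cc2ccccc2)COC1=O
F3 | step 3 | (S)-4-benzyl-3-{(1R)-6,6-dimethyl-2-methylidene-4-[(trifluoromethylsulfonyl)oxy]cyclohex-4-ene-1-carbonyl}oxazolidin-2-one | C=C1CC(OS(=O)(=O)C(F)(F)F)=CC(C)(C)[C@@H]1C(=O)N1[C@@H](Cc2ccccc2)COC1=O
F4 | step 4 | (1R)-6,6-dimethyl-2-methylidenecyclohex-4-ene-1-carboxylic acid | C=C1CC=CC(C)(C)[C@@H]1C(=O)O
F5 | step 14 | (1S,2E)-3-[(1S,3S,4R)-3-bromo-4-hydroxy-4-methylcyclohexyl]-1-[(1R)-6,6-dimethyl-2-methylidenecyclohex-4-en-1-yl]but-2-en-1-ol | C=C1CC=CC(C)(C)[C@@H]1[C@@H](O)/C=C(\C)[C@@H]1C[C@H](Br)[C@](C)(O)CC1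
F6 | step 14 | (2E)-3-[(1S,3S,4R)-3-bromo-4-hydroxy-4-methylcyclohexyl]-1-[(1R)-6,6-dimethyl-2-methylidenecyclohex-4-en-1-yl]but-2-en-1-one | C=C1CC=CC(C)(C)[C@@H]1C(=O)/C=C(\C)[C@@H]1C[C@H](Br)[C@](C)(O)CC1
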